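With 0.05 mol% of free catalyst, each catalyst had to make 2000 turns of the cycle to use up the charge of starting material, so I looked for the time of one turn.

    2 starting material → homo dimer (k1 = 0.122 /M/s)
    catalyst intermediate E → free catalyst + product (k2 = 530 /s)
    catalyst intermediate D ⇌ catalyst intermediate E (K3 = 0.354, k3 = 518 /s)
    partner + protic impurity → quenched reagent (k4 = 306 /M/s)
    catalyst intermediate B → by-product + catalyst intermediate C (k5 = 1160 /s)
    catalyst intermediate A → catalyst intermediate B (k6 = 757 /s)
    starting material + catalyst intermediate C ⇌ catalyst intermediate D (K7 = 1850 /M, k7 = 7.57 × 10⁵ /M/s)
    partner + free catalyst ⇌ catalyst intermediate A (K8 = 586 /M, k8 = 6.45 × 10⁵ /M/s)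

| flask | starting material | partner | protic impurity | free catalyst | time | remark |
|---|---|---|---|---|---|---|
| violet | 0.0010 M | 1.05 equiv | 0.200 mM | 0.05 mol% | 15 s | everything together in a closed stirred flask, run for 15 s |
| green | 0.0010 M | 1.05 equiv (fed, over 15.0 s) | 0.200 mM | 0.05 mol% | 15 s | all but partner at the start; partner goes in evenly over 15.0 s, the run ends at 15 s |
| red | 0.0010 M | 1.05 equiv | 0.200 mM | 0.05 mol% |  | one stirred flow tank at steady state, fed with the mixture as stated, mean residence time 15 s |
| blue | 0.0010 M | 1.05 equiv | 0.200 mM | 0.05 mol% |  | a single well-mixed tank run continuously and read at steady state, 45.0 s in it on average |

- order of the set-ups by the amount of product at the outlet or at the end, in percent of the starting material put in, highest first (violet / green / red / blue)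
- amount of product at the outlet or at the end, in percent of the starting material put in, violet
- amount of product at the outlet or at the end, in percent of the starting material put in, green
- amount of product at the outlet or at the end, in percent of the starting material put in, red
- amount of product at the outlet or at the end, in percent of the starting material put in, blue

- a species is counted by the starting material in it: one homo dimer counts as two
- two of one species on the left: rate k times its square, two consumed each time
- the stated concentrations are those of everything mixed, before any reaction; amounts are the same in each set-up
- the feed brings no volume worth counting
- run time (violet): 15 s

- I expected the end state near 85.0% product as a fraction of the charge: one partner goes into each product and one into each quenched reagent, so partner is the limiting reagent once protic impurity has taken its share.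
- On the fastest rung stood the first-order steps through catalyst intermediates A, B, D and E. Since E falls back 2.76 times as fast as it goes on, they hold a catalyst for a fixed part of 11.3 ms per turn.
- Next came the pseudo-first-order waits for the two reagents, with unproductive bindings counted. Of partner bindings, 40.7% go on, and of starting material bindings, 0.266 of E goes on, which leaves 25.2%. At full charge the waits are 3.62 ms for partner and 5.25 ms for starting material.
- The turn time is the fixed part plus each wait divided by the fraction of that reagent's own charge still free; at the charge it is 20.2 ms.
- Protic impurity came next, with a half-life of 2.16 s against partner at its charge, shorter than the run in violet, while a turn is far shorter still.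
- Product then accrues at the loading over the turn time, 0.0248 /s of the charge at the start. With the turn held at its charge value, this gave estimates of 37.2% in 15 s and 112% in blue, and the second is more than the end state, so blue's turn must lengthen.
- Slowest was homo dimer, with a first half-life of 4100 s, far beyond both 15 s and 45.0 s, so I dropped it.
- I ranked blue first, its stay being longer. I put violet next, starting from the charge while red works at its outlet fractions, and green last, with partner entering at 0.0700 /s of the charge.
- The forecast gave blue > violet > red > green, with 32.4% for violet, 24% for green, 29.8% for red and 60% for blue, and held that “the slow feed comes last because partner stays low”.
- The simulation gave blue > violet > red > green, with 32.6% for violet, 24.2% for green, 29.8% for red and 59.9% for blue.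
- Loading times run time over yield reads green's mean turn as 30.9 ms, against 20.2 ms at the charge. Green's low yield came from two things acting together, each a part: the early reading, since at 150 s green gave 85.1%, and the fall back of catalyst intermediate E to catalyst intermediate D, since with that reverse step struck out green gave 33.4% in place of 24.2%.
- For the neighbour, green with 0.2 mol% of free catalyst, the turn time at the charge gives a demand of 0.0990 /s of the charge, more than the partner feed, so I expected product to follow the feed and fall short of 4.00 times green's yield. The computed result was 67.3% product, with 25% of partner left against 62% in green.

The constants are made up.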